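**Assumption:** the SMILES is read as drawn, (3R,3aS,4S,6R,7S,8aR); the sense of induction of the copper catalyst in step 4 is not asserted, and the ligand enantiomer is fixed in a first screen.

**Retrosynthetic overview**
- Target ⇐ acylation of an epoxy diol, which comes from hydroxyl-directed epoxidation of diol 18 (oxirane formed last).
- Seven-membered ring ⇐ ring-closing metathesis of an allyl/methallyl diene; the carbinol ⇐ chelation-controlled methallylation of a cyclopentane carbaldehyde.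
- Angular methyl and ring-fusion hydrogen ⇐ reductive cleavage of a bicyclo[3.1.0]hexane carbaldehyde, whose cyclopropane CH2 is the latent methyl.
- Key step: enantioselective intramolecular cyclopropanation of an acyclic α-diazo-β-keto amide closes the cyclopentanone and the cyclopropane together; isopropyl then enters anti to the cyclopropane.
- Ring order: cyclopropane + cyclopentane (one event) → cyclopropane cleaved → cycloheptene → oxirane.

**Route**

Step 1
Reactants: 1 3-chloro-2-(chloromethyl)prop-1-ene (3 equiv); 2 vinylmagnesium bromide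
Product: 3 2-(chloromethyl)penta-1,4-diene
Conditions: CuI (5 mol %), THF, −20 → 0 °C
Reagents that add atoms: none
Why: Copper-catalysed allyl–vinyl Grignard cross-coupling; SN2 and SN2′ give the same product because 1 is symmetric, and excess 1 suppresses double substitution; no stereocenter.

Step 2
Reactants: 4 N-methoxy-N-methyl-3-oxobutanamide; 3 2-(chloromethyl)penta-1,4-diene
Product: 6 N-methoxy-N-methyl-6-methylidene-3-oxonon-8-enamide, via dianion 5 (not isolated)
Conditions: NaH, THF, 0 °C; n-BuLi, −10 °C; then 3, −10 → 23 °C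
Reagents that add atoms: none
Why: Weiler-type γ-alkylation of an acetoacetamide dianion, the terminal carbanion being the more nucleophilic site; no stereocenter.

Step 3
Reactants: 6 N-methoxy-N-methyl-6-methylidene-3-oxonon-8-enamide
Product: 7 2-diazo-N-methoxy-N-methyl-6-methylidene-3-oxonon-8-enamide
Conditions: 4-acetamidobenzenesulfonyl azide, Et3N, MeCN, 0 → 23 °C
Reagents that add atoms: 4-acetamidobenzenesulfonyl azide, CC(=O)Nc1ccc(cc1)S(=O)(=O)N=[N+]=[N-]
Why: Regitz diazo transfer to the active methylene.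

Step 4
Reactants: 7 2-diazo-N-methoxy-N-methyl-6-methylidene-3-oxonon-8-enamide
Product: 9 (1S,5R)-N-methoxy-N-methyl-2-oxo-5-(prop-2-en-1-yl)bicyclo[3.1.0]hexane-1-carboxamide, via copper carbene 8 (not isolated)
Conditions: [Cu(MeCN)4]PF6 (5 mol %), tBu-box (6 mol %) as the single enantiomer that gives (1S,5R)-9, toluene, 50 °C, slow addition
Reagents that add atoms: none
Why: Enantioselective intramolecular cyclopropanation (copper–bis(oxazoline) carbene transfer, extended here from keto sulfones and esters to a keto Weinreb amide): the carbene adds 5-exo to the 1,1-disubstituted alkene, closing cyclopentanone and cyclopropane in one event; the cis fusion is forced and the ligand selects the alkene face, fixing C5 (the future quaternary carbon) and C1.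

Step 5
Reactants: 9 (1S,5R)-N-methoxy-N-methyl-2-oxo-5-(prop-2-en-1-yl)bicyclo[3.1.0]hexane-1-carboxamide; 10 isopropylmagnesium chloride
Product: 11 (1S,2R,5R)-2-hydroxy-N-methoxy-N-methyl-2-(propan-2-yl)-5-(prop-2-en-1-yl)bicyclo[3.1.0]hexane-1-carboxamide
Conditions: CeCl3 (anhydrous, 2.5 equiv), THF, −78 → −40 °C
Reagents that add atoms: none
Why: Imamoto organocerium 1,2-addition (ketone faster than Weinreb amide, non-basic toward the C3 protons); Ce/Mg chelation should hold the amide carbonyl in the ketone plane, so the nucleophile is expected to enter anti to the cyclopropane CH2, placing OH cis and isopropyl trans to the future methyl.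

Step 6
Reactants: 11 (1S,2R,5R)-2-hydroxy-N-methoxy-N-methyl-2-(propan-2-yl)-5-(prop-2-en-1-yl)bicyclo[3.1.0]hexane-1-carboxamide
Product: 12 (1S,2R,5R)-2-hydroxy-2-(propan-2-yl)-5-(prop-2-en-1-yl)bicyclo[3.1.0]hexane-1-carbaldehyde
Conditions: LiAlH4 (1.5 equiv), THF, −40 → 0 °C
Reagents that add atoms: none
Why: Weinreb amide reduction stops at the aldehyde through the stable chelated tetrahedral intermediate; C1 is quaternary, so nothing can epimerise.

Step 7
Reactants: 12 (1S,2R,5R)-2-hydroxy-2-(propan-2-yl)-5-(prop-2-en-1-yl)bicyclo[3.1.0]hexane-1-carbaldehyde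
Product: 15 (1R,2R,5R)-2-hydroxy-5-methyl-2-(propan-2-yl)-5-(prop-2-en-1-yl)cyclopentane-1-carbaldehyde, via dilithium enolate alkoxide 13 (not isolated), via C1-epimeric aldehyde 14 (not isolated)
Conditions: Li (4 equiv), NH3(l)/THF, −78 °C; solid NH4Cl; then DBU (0.2 equiv), CH2Cl2, 23 °C
Reagents that add atoms: none
Why: Dissolving-metal cleavage of a conjugated cyclopropyl carbonyl (precedent is for cyclopropyl ketones; the aldehyde is an extension): the C1–C6 bond breaks toward the primary carbanion, turning the cyclopropane CH2 into the angular methyl, and DBU then equilibrates C1 so the formyl group lies trans to isopropyl and allyl.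

Step 8
Reactants: 15 (1R,2R,5R)-2-hydroxy-5-methyl-2-(propan-2-yl)-5-(prop-2-en-1-yl)cyclopentane-1-carbaldehyde; 16 (2-methylprop-2-en-1-yl)magnesium chloride (3 equiv)
Product: 17 (1R,2S,3R)-2-[(1S)-1-hydroxy-3-methylbut-3-en-1-yl]-3-methyl-1-(propan-2-yl)-3-(prop-2-en-1-yl)cyclopentan-1-ol
Conditions: THF, −78 → −40 °C
Reagents that add atoms: none
Why: Cram-chelate Grignard addition: the first equivalent makes the magnesium alkoxide of the cis tertiary hydroxyl, which chelates the aldehyde; attack on the exposed face away from the quaternary carbon gives the (S)-carbinol.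

Step 9
Reactants: 17 (1R,2S,3R)-2-[(1S)-1-hydroxy-3-methylbut-3-en-1-yl]-3-methyl-1-(propan-2-yl)-3-(prop-2-en-1-yl)cyclopentan-1-ol
Product: 18 (3R,3aS,4S,8aR)-6,8a-dimethyl-3-(propan-2-yl)-1,2,3,3a,4,5,8,8a-octahydroazulene-3,4-diol
Conditions: second-generation Grubbs catalyst RuCl2(=CHPh)(PCy3)(H2IMes) (5 mol %), CH2Cl2 (5 mM), 40 °C
Reagents that add atoms: none
Why: Ring-closing metathesis of the allyl and methallyl groups gives the trisubstituted cycloheptene; the trans ring fusion is already fixed by the two cyclopentane stereocenters.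

Step 10
Reactants: 18 (3R,3aS,4S,8aR)-6,8a-dimethyl-3-(propan-2-yl)-1,2,3,3a,4,5,8,8a-octahydroazulene-3,4-diol
Product: 19 (3R,3aS,4S,6R,7S,8aR)-6,7-epoxy-6,8a-dimethyl-3-(propan-2-yl)decahydroazulene-3,4-diol
Conditions: VO(acac)2 (5 mol %), t-BuOOH (1.5 equiv), CH2Cl2, 0 → 23 °C
Reagents that add atoms: tert-butyl hydroperoxide, CC(C)(C)OO
Why: Vanadium-catalysed hydroxyl-directed epoxidation of a homoallylic alcohol: oxygen is delivered syn to the C4 hydroxyl, which is also the face opposite the angular methyl, setting both oxirane carbons.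

Step 11
Reactants: 19 (3R,3aS,4S,6R,7S,8aR)-6,7-epoxy-6,8a-dimethyl-3-(propan-2-yl)decahydroazulene-3,4-diol; 20 4-acetoxybenzoyl chloride
Product: 21 (3R,3aS,4S,6R,7S,8aR)-6,7-epoxy-3-hydroxy-6,8a-dimethyl-3-(propan-2-yl)decahydroazulen-4-yl 4-(acetyloxy)benzoate
Conditions: pyridine (3 equiv), DMAP (0.2 equiv), CH2Cl2, 0 → 23 °C
Reagents that add atoms: none
Why: DMAP-catalysed acylation of the secondary alcohol; the tertiary alcohol does not react and the base keeps the epoxide away from acid.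

Step 12
Reactants: 21 (3R,3aS,4S,6R,7S,8aR)-6,7-epoxy-3-hydroxy-6,8a-dimethyl-3-(propan-2-yl)decahydroazulen-4-yl 4-(acetyloxy)benzoate
Product: 22 (3R,3aS,4S,6R,7S,8aR)-6,7-epoxy-3-hydroxy-6,8a-dimethyl-3-(propan-2-yl)decahydroazulen-4-yl 4-hydroxybenzoate
Conditions: K2CO3 (0.2 equiv), MeOH, 0 °C, 30 min
Reagents that add atoms: none
Why: Zemplén-type transesterification of the aryl acetate; the liberated phenoxide deactivates the hindered benzoate toward methanolysis, and the epoxide is stable to mild base.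

**Compound list**
1 | 3-chloro-2-(chloromethyl)prop-1-ene | ClCC(=C)CCl | starting material
2 | vinylmagnesium bromide | C=C[Mg]Br | starting material
3 | 2-(chloromethyl)penta-1,4-diene | ClCC(=C)CC=C | intermediate
4 | N-methoxy-N-methyl-3-oxobutanamide | CC(=O)CC(=O)N(C)OC | starting material
5 | lithium sodium dianion (bis-enolate) of 4 | [Li+].[Na+].C=C([O-])C=C([O-])N(C)OC | intermediate
6 | N-methoxy-N-methyl-6-methylidene-3-oxonon-8-enamide | C=CCC(=C)CCC(=O)CC(=O)N(C)OC | intermediate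
7 | 2-diazo-N-methoxy-N-methyl-6-methylidene-3-oxonon-8-enamide | C=CCC(=C)CCC(=O)C(=[N+]=[N-])C(=O)N(C)OC | intermediate
8 | copper carbene from 7 (bis(oxazoline) ligand not shown) | C=CCC(=C)CCC(=O)C(=[Cu])C(=O)N(C)OC | intermediate
9 | (1S,5R)-N-methoxy-N-methyl-2-oxo-5-(prop-2-en-1-yl)bicyclo[3.1.0]hexane-1-carboxamide | O=C1CC[C@@]2(CC=C)C[C@@]12C(=O)N(C)OC | intermediate
10 | isopropylmagnesium chloride | CC(C)[Mg]Cl | starting material
11 | (1S,2R,5R)-2-hydroxy-N-methoxy-N-methyl-2-(propan-2-yl)-5-(prop-2-en-1-yl)bicyclo[3.1.0]hexane-1-carboxamide | CC(C)[C@]1(O)CC[C@@]2(CC=C)C[C@@]12C(=O)N(C)OC | intermediate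
12 | (1S,2R,5R)-2-hydroxy-2-(propan-2-yl)-5-(prop-2-en-1-yl)bicyclo[3.1.0]hexane-1-carbaldehyde | CC(C)[C@]1(O)CC[C@@]2(CC=C)C[C@@]12C=O | intermediate
13 | dilithium enolate alkoxide from ring opening of 12 | CC(C)[C@]1([O-])CC[C@](C)(CC=C)C1=C[O-].[Li+].[Li+] | intermediate
14 | (1S,2R,5R)-2-hydroxy-5-methyl-2-(propan-2-yl)-5-(prop-2-en-1-yl)cyclopentane-1-carbaldehyde (kinetic C1 epimer) | CC(C)[C@]1(O)CC[C@](C)(CC=C)[C@@H]1C=O | intermediate
15 | (1R,2R,5R)-2-hydroxy-5-methyl-2-(propan-2-yl)-5-(prop-2-en-1-yl)cyclopentane-1-carbaldehyde | CC(C)[C@]1(O)CC[C@](C)(CC=C)[C@H]1C=O | intermediate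
16 | (2-methylprop-2-en-1-yl)magnesium chloride | CC(=C)C[Mg]Cl | starting material
17 | (1R,2S,3R)-2-[(1S)-1-hydroxy-3-methylbut-3-en-1-yl]-3-methyl-1-(propan-2-yl)-3-(prop-2-en-1-yl)cyclopentan-1-ol | CC(C)[C@]1(O)CC[C@](C)(CC=C)[C@H]1[C@@H](O)CC(C)=C | intermediate
18 | (3R,3aS,4S,8aR)-6,8a-dimethyl-3-(propan-2-yl)-1,2,3,3a,4,5,8,8a-octahydroazulene-3,4-diol | CC(C)[C@]1(O)CC[C@]2(C)CC=C(C)C[C@H](O)[C@H]21 | intermediate
19 | (3R,3aS,4S,6R,7S,8aR)-6,7-epoxy-6,8a-dimethyl-3-(propan-2-yl)decahydroazulene-3,4-diol | CC(C)[C@]1(O)CC[C@]2(C)C[C@@H]3O[C@]3(C)C[C@H](O)[C@H]21 | intermediate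
20 | 4-acetoxybenzoyl chloride | CC(=O)Oc1ccc(cc1)C(Cl)=O | starting material
21 | (3R,3aS,4S,6R,7S,8aR)-6,7-epoxy-3-hydroxy-6,8a-dimethyl-3-(propan-2-yl)decahydroazulen-4-yl 4-(acetyloxy)benzoate | CC(C)[C@]1(O)CC[C@]2(C)C[C@@H]3O[C@]3(C)C[C@H](OC(=O)c3ccc(OC(C)=O)cc3)[C@H]21 | intermediate
22 | (3R,3aS,4S,6R,7S,8aR)-6,7-epoxy-3-hydroxy-6,8a-dimethyl-3-(propan-2-yl)decahydroazulen-4-yl 4-hydroxybenzoate | CC(C)[C@]1(O)CC[C@]2(C)C[C@@H]3O[C@]3(C)C[C@H](OC(=O)c3ccc(O)cc3)[C@H]21 | target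

**Step count and risks**

Total steps: 12. Longest linear sequence: 12 steps (1 → 22; 4 joins in step 2).

Most likely to fail: steps 4, 7 and 8. Step 5 is the next concern, since the route depends on isopropyl adding anti to the cyclopropane at a hindered ketone.

Step 4 may give low enantiomeric excess or C–H insertion, because the keto Weinreb amide is an untested acceptor for this catalyst. The fallback sets out from 3 and returns at 12, replacing catalyst control by a separable chiral auxiliary. Alkylate the dianion of commercial (1R,2S,5R)-menthyl acetoacetate with 3 to give (1R,2S,5R)-menthyl 6-methylidene-3-oxonon-8-enoate F1. Diazo transfer gives (1R,2S,5R)-menthyl 2-diazo-6-methylidene-3-oxonon-8-enoate F2. Cyclise with Rh2(OAc)4 and separate the two diastereomers by chromatography or crystallisation to obtain (1R,2S,5R)-menthyl (1S,5R)-2-oxo-5-(prop-2-en-1-yl)bicyclo[3.1.0]hexane-1-carboxylate F3. Add iPrMgCl/CeCl3 as in step 5 to give (1R,2S,5R)-menthyl (1S,2R,5R)-2-hydroxy-2-(propan-2-yl)-5-(prop-2-en-1-yl)bicyclo[3.1.0]hexane-1-carboxylate F4. Reduce with LiAlH4 to (1R,2R,5R)-1-(hydroxymethyl)-2-(propan-2-yl)-5-(prop-2-en-1-yl)bicyclo[3.1.0]hexan-2-ol F5, recovering menthol. Oxidise the primary alcohol with TEMPO and PhI(OAc)2 to reach 12.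

Step 7 may over-reduce the aldehyde instead of cleaving the ring, or the β-hydroxy aldehyde may undergo retro-aldol during equilibration. The fallback sets out from 11 and returns at 15, doing the cleavage on a ketone, the textbook substrate. Methylmagnesium bromide converts 11 into 1-[(1S,2R,5R)-2-hydroxy-2-(propan-2-yl)-5-(prop-2-en-1-yl)bicyclo[3.1.0]hexan-1-yl]ethan-1-one F6. Li in NH3 followed by K2CO3 in methanol gives 1-[(1R,2R,5R)-2-hydroxy-5-methyl-2-(propan-2-yl)-5-(prop-2-en-1-yl)cyclopentyl]ethan-1-one F7. Hydroxylate the kinetic methyl enolate (LiN(iPr)2, then 2-(phenylsulfonyl)-3-phenyloxaziridine) to 2-hydroxy-1-[(1R,2R,5R)-2-hydroxy-5-methyl-2-(propan-2-yl)-5-(prop-2-en-1-yl)cyclopentyl]ethan-1-one F8. NaBH4 gives 1-[(1S,2R,5R)-2-hydroxy-5-methyl-2-(propan-2-yl)-5-(prop-2-en-1-yl)cyclopentyl]ethane-1,2-diol F9 as a mixture of carbinol epimers. NaIO4 cleaves the 1,2-diol to 15.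

Step 8 may give poor diastereoselectivity, since allyl-type Grignard reagents often escape chelation control. The fallback sets out from 15 and returns at 17, building the carbinol by an open-transition-state aldol instead. A MgBr2·OEt2-mediated, chelation-controlled Mukaiyama aldol of 15 with 2-(trimethylsilyloxy)propene gives (4S)-4-hydroxy-4-[(1S,2R,5R)-2-hydroxy-5-methyl-2-(propan-2-yl)-5-(prop-2-en-1-yl)cyclopentyl]butan-2-one F10. Wittig methylenation of the methyl ketone with Ph3P=CH2 gives 17.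

**Further compounds**
F1 | step 4 | (1R,2S,5R)-menthyl 6-methylidene-3-oxonon-8-enoate | CC(C)[C@@H]1CC[C@@H](C)C[C@H]1OC(=O)CC(=O)CCC(=C)CC=C
F2 | step 4 | (1R,2S,5R)-menthyl 2-diazo-6-methylidene-3-oxonon-8-enoate | CC(C)[C@@H]1CC[C@@H](C)C[C@H]1OC(=O)C(=[N+]=[N-])C(=O)CCC(=C)CC=C
F3 | step 4 | (1R,2S,5R)-menthyl (1S,5R)-2-oxo-5-(prop-2-en-1-yl)bicyclo[3.1.0]hexane-1-carboxylate | O=C1CC[C@@]2(CC=C)C[C@@]12C(=O)O[C@@H]3C[C@H](C)CC[C@H]3C(C)C
F4 | step 4 | (1R,2S,5R)-menthyl (1S,2R,5R)-2-hydroxy-2-(propan-2-yl)-5-(prop-2-en-1-yl)bicyclo[3.1.0]hexane-1-carboxylate | CC(C)[C@]1(O)CC[C@@]2(CC=C)C[C@@]12C(=O)O[C@@H]3C[C@H](C)CC[C@H]3C(C)C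
F5 | step 4 | (1R,2R,5R)-1-(hydroxymethyl)-2-(propan-2-yl)-5-(prop-2-en-1-yl)bicyclo[3.1.0]hexan-2-ol | CC(C)[C@]1(O)CC[C@@]2(CC=C)C[C@@]12CO
F6 | step 7 | 1-[(1S,2R,5R)-2-hydroxy-2-(propan-2-yl)-5-(prop-2-en-1-yl)bicyclo[3.1.0]hexan-1-yl]ethan-1-one | CC(C)[C@]1(O)CC[C@@]2(CC=C)C[C@@]12C(C)=O
F7 | step 7 | 1-[(1R,2R,5R)-2-hydroxy-5-methyl-2-(propan-2-yl)-5-(prop-2-en-1-yl)cyclopentyl]ethan-1-one | CC(C)[C@]1(O)CC[C@](C)(CC=C)[C@H]1C(C)=O
F8 | step 7 | 2-hydroxy-1-[(1R,2R,5R)-2-hydroxy-5-methyl-2-(propan-2-yl)-5-(prop-2-en-1-yl)cyclopentyl]ethan-1-one | CC(C)[C@]1(O)CC[C@](C)(CC=C)[C@H]1C(=O)CO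
F9 | step 7 | 1-[(1S,2R,5R)-2-hydroxy-5-methyl-2-(propan-2-yl)-5-(prop-2-en-1-yl)cyclopentyl]ethane-1,2-diol (both carbinol epimers) | CC(C)[C@]1(O)CC[C@](C)(CC=C)[C@H]1C(O)CO
F10 | step 8 | (4S)-4-hydroxy-4-[(1S,2R,5R)-2-hydroxy-5-methyl-2-(propan-2-yl)-5-(prop-2-en-1-yl)cyclopentyl]butan-2-one | CC(C)[C@]1(O)CC[C@](C)(CC=C)[C@H]1[C@@H](O)CC(C)=O
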